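## The problem

The target is a 3,5-diformylphloroglucinol joined through a benzylic methine C1′, which also carries an isobutyl group, to the quaternary carbon C4 of a guaiane-type hydroazulene. The cyclopentane (C1–C5) is fused along C1–C5 to a seven-membered ring (C1, C5–C10) whose only alkene, C5=C6, is exocyclic to the small ring. Five stereocentres must be set: C1′ and C4 are neighbours on an open chain (a tertiary benzylic centre beside an all-carbon quaternary one), C1 and C10 are neighbours on the large ring with their hydrogens cis, and C7 carries the 2-hydroxyprop-2-yl group beyond the alkene. The C1′/C4 pair cannot be controlled reliably from the ring centres and has to be built under its own control. An oxygen placed on C8, next to C7, can pass its configuration to C10 and C1 if the transfer is concerted. The sensitive groups are the tertiary homoallylic alcohol (ionisation, dehydration), the trisubstituted alkene (migration), the allylic C1–H once a carbonyl sits on C2, and the electron-rich ring with two aldehydes and three free phenols. The enabling feature is the run C2–C1–C5=C6–C7–C8: closed by an oxygen between C2 and C8 it is an ε-lactone, and an (E)-propenyl group on C8 supplies C9, C10 and the C10 methyl. A [3,3] shift of the lactone enol derivative then trades the easy O–C8 ester bond for the hard C1–C10 bond.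

## Retrosynthesis

**Aromatic endgame.** Target 46 is traced to silyl ether 45, to trimethyl ether 44 and, by cutting both aryl–CHO bonds, to arene 41. A formylated phloroglucinol would not survive enolates, organometallics or metathesis, whereas the 2,4,6-trimethoxyphenyl group does. Its two free positions each lie between two methoxy groups, so they can be lithiated and formylated without the Lewis acid that the tertiary silyl ether would not tolerate. The forward steps must remove three methyl groups by attack at carbon, not by acid.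

**Five-membered ring.** Arene 41 comes from triene 40 by saturation of C2=C3 and C8=C9, and 40 from diene 39 by cutting C2=C3 (ring-closing metathesis). An aldol or alkylation closure would need extra functional groups on C2 and C3. Metathesis needs only a propenyl group on C4 and a vinyl group on C1, and the latter comes from acid 36 through alcohol 37 and aldehyde 38. Hydrogenation creates no stereocentre but must spare C5=C6, and the chemistry at C2 must not epimerise C1.

**Key disconnection.** Acid 36 is cut at C1–C10 with re-formation of O–C8, which leads to ε-lactone 32. This replaces a cycloheptadiene with two adjacent cis stereocentres by a lactone made through esterification, and it lets the aldol-derived centre C8 control C1 and C10. The alternative cut at C5=C6 by metathesis would need a 1,1-disubstituted alkene beside the quaternary carbon. An open-chain ester-enolate Claisen rearrangement would give a trans C8=C9 alkene, which cannot lie in a seven-membered ring.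

**Lactone.** Lactone 32 is the deconjugated isomer of lactone 30, which is opened at the C2–O bond to hydroxy acid 28. The conjugated isomer is the one that enol triflate chemistry delivers with secure geometry. One kinetic protonation of its potassium dienolate moves the alkene, and the ring fixes C5=C6 as cis.

**Fragment union.** Acid 28 comes from ester 27, which is cut at C5–C6 into enol triflate 12 and organozinc 26, made from iodide 24. This sp2–sp3 cut divides the molecule into halves of similar size and places the stereochemistry of the trisubstituted alkene in the enol triflate. A carbonyl olefination at C5=C6 would have to join a quaternary-substituted carbon to a branched aldehyde with no control of geometry.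

**Aldol half.** Iodide 24 is traced through alcohol 23 and silyl ether 22 to aldol 21, which is cut at C7–C8 into imide 18 and crotonaldehyde 19. Imide 18 comes from acid 15 and oxazolidinone 16, and 15 from hydroxy acid 13. The lactone needs the C7 substituent anti to the C8–O bond, which is the syn aldol, so a boron aldol reaction sets both centres at once.

**C1–C2 unit.** Triflate 12 comes from β-keto ester 11, which is cut at C5–C1 (Claisen condensation with an acetate enolate) to ester 10. Ester 10 has no α-hydrogen and can act only as the acceptor. The ketone can enolise only toward C1, so the triflate geometry is unambiguous.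

**Quaternary carbon.** Ester 10 is the ring-opened, O-methylated form of dihydrocoumarin 8, which comes from allyl lactone 7, then from 6 and 5 by removing the C4 methyl and the C4–C3 bond. The phenol oxygen of the future aryl group ties C1′ and C4 into one six-membered lactone. Two successive enolate alkylations, each anti to the isobutyl group, then fix the open-chain C1′/C4 relationship. An acyclic route would depend on 1,2-induction at a quaternary centre.

**C1′.** Lactone 5 comes from lactol 4, which is cut at the aryl–C1′ bond into enal 2 and phenol 3, and 2 is made from isovaleraldehyde 1. A catalyst-controlled conjugate addition sets the first stereocentre of this half, and all later centres of the half follow from it.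

## Roads not taken

**Alternative 1:** The aromatic ring is made last. The cut runs through the two ring bonds that join the hydroxyl-bearing carbons flanking the ipso carbon to the two ester-bearing carbons. Malonyl dichloride A1, carrying C1′ and the complete hydroazulene on its central carbon, would C-acylate dimethyl 3-oxoglutarate A2 twice under soft-enolisation conditions (MgCl2, NEt3). The cyclic triketone would then tautomerise to isophthalate A3.
- Merits: the oxygenation pattern arrives complete and unprotected, so no late electrophilic substitution and no threefold demethylation are needed. In that respect this road is better than the present plan.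
- Weak points: the C1′ centre beside quaternary C4 must now be made as a malonate-bearing carbon, which is harder than as an aryl-bearing one. A diacid chloride must be generated on a full-size fragment that holds a tertiary silyl ether and an alkene. O-acylation competes with C-acylation. The two esters of A3 still have to be taken down to aldehydes on a triphenol.
- Comparison: the step does nothing for the ring system or for C1/C10. The present plan accepts a harsher aromatic endgame but uses the arene early as a stereocontrol template.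

**Alternative 2:** The hydroazulene is reached from a decalin. Treatment of diol monomesylate A4 with KOtBu would form the tertiary C6 alkoxide. C1 would then migrate from C6 to C5 with loss of the sulfonate, contracting one ring to the cyclopentane and expanding the other to cycloheptanone A5.
- Merits: decalins are familiar, and the 1,2-shift is stereospecific (retention at C1, inversion at C5). Its predictability is as good as that of a sigmatropic shift.
- Weak points: A4 must already contain C1, C4, C7, C10, C1′ and an equatorial sulfonate on a hindered secondary carbon beside the quaternary centre. A5 lacks the C5=C6 alkene, and the C6 ketone can enolise toward either C5 or C7, the latter being an epimerisable stereocentre. The alkene then needs a reduction–elimination or enol triflate sequence with a regiochemical risk.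
- Comparison: the present plan delivers C5=C6 in place and derives C1 and C10 from a single aldol centre, at the price of a less common key step.

**Alternative 3:** The cut is at C1′, on both the aryl–C1′ and the C1′–CH2 bonds. Aldehyde A6 would condense with 2,4-diformylphloroglucinol A7 to ortho-quinone methide A8. Allylsilane A9 would attack A8 at C1′ in the same flask, giving methallyl compound A10, and one selective hydrogenation would finish the synthesis.
- Merits: this is the shortest aromatic endgame, with no protecting groups on the arene, no formylation and no demethylation. On step count for that part it is clearly better than the present plan.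
- Weak points: the configuration at C1′ would rest on the facial bias of an acyclic quinone methide beside a quaternary carbon, which is not predictable. Condensation of a neopentyl aldehyde with the deactivated phloroglucinol is slow. The quinone methide can be trapped within the molecule by C5=C6 (hetero-Diels–Alder) or by the tertiary alcohol. The synthesis of A6 with C1, C4, C7 and C10 in place remains unsolved.
- Comparison: the present plan fixes C1′ by a catalyst and relays it to C4 through a ring, and it never exposes a free quinone methide to the alkene.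

Key step: step 20

Assumption: carbons are labelled by guaiane numbering throughout (C11 is the carbinol carbon on C7, C1′ the benzylic carbon on C4), and the sense of induction in step 2 is taken from the usual face-shielding model of prolinol silyl ether iminium ions.

Step 1
Reactants: 1 isovaleraldehyde (3-methylbutanal)
Product: 2 (E)-5-methylhex-2-enal
Conditions: Ph3P=CHCHO, toluene, 80 °C
Reagents that add atoms: (formylmethylene)triphenylphosphorane, O=CC=P(c1ccccc1)(c1ccccc1)c1ccccc1
Why: Wittig olefination with the formyl-stabilised ylide, which gives the (E)-enal; one equivalent of ylide limits a second homologation.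

Step 2
Reactants: 2 (E)-5-methylhex-2-enal; 3 3,5-dimethoxyphenol
Product: 4 (4S)-5,7-dimethoxy-4-(2-methylpropyl)chroman-2-ol
Conditions: (R)-α,α-diphenylprolinol trimethylsilyl ether (20 mol %), PhCO2H (20 mol %), toluene, 0 °C
Reagents that add atoms: none
Why: Iminium-ion Friedel–Crafts alkylation of the electron-rich phenol followed by hemiacetal closure; the diphenyl(silyloxy)methyl group shields one face of the (E)-iminium ion, so the ring carbon ortho to the hydroxyl adds to the open face and sets C1′ (4S), and ring closure makes the ortho pathway the productive one.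

Step 3
Reactants: 4 (4S)-5,7-dimethoxy-4-(2-methylpropyl)chroman-2-ol
Product: 5 (4S)-5,7-dimethoxy-4-(2-methylpropyl)chroman-2-one
Conditions: TEMPO (10 mol %), PhI(OAc)2, CH2Cl2, rt
Reagents that add atoms: none
Why: Oxoammonium (TEMPO) oxidation of a lactol to the lactone under neutral conditions that leave the benzylic stereocentre and the electron-rich ring untouched.

Step 4
Reactants: 5 (4S)-5,7-dimethoxy-4-(2-methylpropyl)chroman-2-one
Product: 6 (3S,4S)-3-allyl-5,7-dimethoxy-4-(2-methylpropyl)chroman-2-one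
Conditions: LiN(SiMe3)2, THF, −78 °C; allyl bromide, −78 → −40 °C
Reagents that add atoms: allyl bromide, C=CCBr
Why: Lactone enolate alkylation; the isobutyl group sits pseudoaxial to avoid the peri methoxy group and blocks one enolate face, so allyl enters trans (this centre is re-formed in step 5, so only clean monoalkylation matters here).

Step 5
Reactants: 6 (3S,4S)-3-allyl-5,7-dimethoxy-4-(2-methylpropyl)chroman-2-one
Product: 7 (3R,4R)-3-allyl-5,7-dimethoxy-3-methyl-4-(2-methylpropyl)chroman-2-one
Conditions: KN(SiMe3)2, THF, −78 °C; MeI, −78 → −20 °C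
Reagents that add atoms: iodomethane, CI
Why: Second enolate alkylation creating the quaternary carbon C4; iodomethane again attacks anti to the pseudoaxial isobutyl group, which places methyl trans and allyl cis to it, the C1′/C4 relationship of the target.

Step 6
Reactants: 7 (3R,4R)-3-allyl-5,7-dimethoxy-3-methyl-4-(2-methylpropyl)chroman-2-one
Product: 8 (3R,4R)-5,7-dimethoxy-3-methyl-4-(2-methylpropyl)-3-[(E)-prop-1-enyl]chroman-2-one
Conditions: RuHCl(CO)(PPh3)3 (5 mol %), toluene, 80 °C
Reagents that add atoms: none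
Why: Addition–elimination of the Ru–H species isomerises the terminal allyl group to the (E)-propenyl group; migration cannot pass the quaternary carbon, so it stops after one position.

Step 7
Reactants: 8 (3R,4R)-5,7-dimethoxy-3-methyl-4-(2-methylpropyl)-3-[(E)-prop-1-enyl]chroman-2-one
Product: 10 methyl (2R,3R)-2,5-dimethyl-2-[(E)-prop-1-enyl]-3-(2,4,6-trimethoxyphenyl)hexanoate, via phenol ester 9 (not isolated)
Conditions: K2CO3, MeI, MeOH/acetone, 50 °C
Reagents that add atoms: methanol, CO; iodomethane, CI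
Why: Carbonate-mediated methanolysis of the aryl lactone frees the phenoxide reversibly and Williamson methylation traps it irreversibly; the ester has no α-hydrogen, so nothing can epimerise.

Step 8
Reactants: 10 methyl (2R,3R)-2,5-dimethyl-2-[(E)-prop-1-enyl]-3-(2,4,6-trimethoxyphenyl)hexanoate
Product: 11 2-(trimethylsilyl)ethyl (4R,5R)-4,7-dimethyl-3-oxo-4-[(E)-prop-1-enyl]-5-(2,4,6-trimethoxyphenyl)octanoate
Conditions: CH3CO2CH2CH2SiMe3, LiN(iPr)2 (3 equiv each), THF, −78 → 0 °C; aq. NH4Cl
Reagents that add atoms: 2-(trimethylsilyl)ethyl acetate, CC(=O)OCC[Si](C)(C)C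
Why: Crossed Claisen condensation; ester 10 has no α-hydrogen and can only be the acceptor, and deprotonation of the β-keto ester by the excess acetate enolate drives the addition to the hindered carbonyl.

Step 9
Reactants: 11 2-(trimethylsilyl)ethyl (4R,5R)-4,7-dimethyl-3-oxo-4-[(E)-prop-1-enyl]-5-(2,4,6-trimethoxyphenyl)octanoate
Product: 12 2-(trimethylsilyl)ethyl (2Z,4R,5S)-4,7-dimethyl-4-[(E)-prop-1-enyl]-3-(trifluoromethylsulfonyloxy)-5-(2,4,6-trimethoxyphenyl)oct-2-enoate
Conditions: NaH, THF, 0 °C; PhNTf2, 0 °C → rt; aq. NH4Cl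
Reagents that add atoms: N-phenylbis(trifluoromethanesulfonimide), O=S(=O)(N(c1ccccc1)S(=O)(=O)C(F)(F)F)C(F)(F)F
Why: O-sulfonylation of the sodium-chelated β-keto ester enolate fixes the (Z) geometry (triflate cis to the ester); the ketone can enolise only toward C1 because C4 is quaternary, and the mild triflating agent spares the electron-rich arene.

Step 10
Reactants: 13 3-hydroxy-3-methylbutanoic acid
Product: 15 3-(tert-butyldimethylsilyloxy)-3-methylbutanoic acid, via bis-silyl ester 14 (not isolated)
Conditions: TBSOTf (2.2 equiv), 2,6-lutidine, CH2Cl2, 0 °C → rt; then THF/H2O/AcOH, rt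
Reagents that add atoms: tert-butyldimethylsilyl trifluoromethanesulfonate, CC(C)(C)[Si](C)(C)OS(=O)(=O)C(F)(F)F
Why: The silyl triflate silylates both the tertiary alcohol and the acid, and mild aqueous acid then hydrolyses only the labile silyl ester, leaving the hindered tertiary silyl ether.

Step 11
Reactants: 15 3-(tert-butyldimethylsilyloxy)-3-methylbutanoic acid; 16 (R)-4-benzyl-1,3-oxazolidin-2-one
Product: 18 (R)-4-benzyl-3-[3-(tert-butyldimethylsilyloxy)-3-methylbutanoyl]-1,3-oxazolidin-2-one, via mixed pivalic anhydride 17 (not isolated)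
Conditions: PivCl, Et3N, THF, −20 °C; then 16, LiCl, rt
Reagents that add atoms: none
Why: N-acylation of the oxazolidinone through the mixed pivalic anhydride (LiCl/amine protocol); the nucleophile attacks the less hindered carbonyl of the anhydride.

Step 12
Reactants: 18 (R)-4-benzyl-3-[3-(tert-butyldimethylsilyloxy)-3-methylbutanoyl]-1,3-oxazolidin-2-one; 19 (E)-but-2-enal (crotonaldehyde)
Product: 21 (R)-4-benzyl-3-[(2S,3S,4E)-2-[2-(tert-butyldimethylsilyloxy)propan-2-yl]-3-hydroxyhex-4-enoyl]-1,3-oxazolidin-2-one, via boron enolate 20 (not isolated)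
Conditions: Bu2BOTf, iPr2NEt, CH2Cl2, −78 → 0 °C; 19, −78 → 0 °C; pH 7 buffer, MeOH, H2O2
Reagents that add atoms: none
Why: Evans syn-aldol reaction; the (Z)-boron enolate reacts through a chair Zimmerman–Traxler transition state on the face away from the benzyl group, setting C7 and C8 (syn) in one step, and the aldehyde adds 1,2 because boron activates only the carbonyl.

Step 13
Reactants: 21 (R)-4-benzyl-3-[(2S,3S,4E)-2-[2-(tert-butyldimethylsilyloxy)propan-2-yl]-3-hydroxyhex-4-enoyl]-1,3-oxazolidin-2-one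
Product: 22 (R)-4-benzyl-3-[(2S,3S,4E)-2-[2-(tert-butyldimethylsilyloxy)propan-2-yl]-3-(triethylsilyloxy)hex-4-enoyl]-1,3-oxazolidin-2-one
Conditions: Et3SiOTf, 2,6-lutidine, CH2Cl2, −78 °C
Reagents that add atoms: triethylsilyl trifluoromethanesulfonate, CC[Si](CC)(CC)OS(=O)(=O)C(F)(F)F
Why: Silylation of the hindered secondary allylic alcohol with the reactive silyl triflate and a non-nucleophilic base; this blocks retro-aldol cleavage and gives a group that fluoride later removes in preference to the tertiary silyl ether.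

Step 14
Reactants: 22 (R)-4-benzyl-3-[(2S,3S,4E)-2-[2-(tert-butyldimethylsilyloxy)propan-2-yl]-3-(triethylsilyloxy)hex-4-enoyl]-1,3-oxazolidin-2-one
Product: 23 (2S,3S,4E)-2-[2-(tert-butyldimethylsilyloxy)propan-2-yl]-3-(triethylsilyloxy)hex-4-en-1-ol
Conditions: LiBH4, MeOH (1 equiv), Et2O, 0 °C
Reagents that add atoms: none
Why: Reductive removal of the auxiliary by borohydride attack at the exocyclic imide carbonyl gives the primary alcohol (C6) and returns the oxazolidinone without touching C7.

Step 15
Reactants: 23 (2S,3S,4E)-2-[2-(tert-butyldimethylsilyloxy)propan-2-yl]-3-(triethylsilyloxy)hex-4-en-1-ol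
Product: 24 (2S,3S,4E)-2-[2-(tert-butyldimethylsilyloxy)propan-2-yl]-1-iodo-3-(triethylsilyloxy)hex-4-ene
Conditions: I2, PPh3, imidazole, CH2Cl2, rt
Reagents that add atoms: iodine, II
Why: Appel-type iodination of the primary alcohol by SN2 displacement of the oxyphosphonium ion; the imidazole buffer protects both silyl ethers.

Step 16
Reactants: 24 (2S,3S,4E)-2-[2-(tert-butyldimethylsilyloxy)propan-2-yl]-1-iodo-3-(triethylsilyloxy)hex-4-ene; 12 2-(trimethylsilyl)ethyl (2Z,4R,5S)-4,7-dimethyl-4-[(E)-prop-1-enyl]-3-(trifluoromethylsulfonyloxy)-5-(2,4,6-trimethoxyphenyl)oct-2-enoate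
Product: 27 2-(trimethylsilyl)ethyl (2E,5S,6S,7E)-5-[2-(tert-butyldimethylsilyloxy)propan-2-yl]-3-[(2E,4R,5S)-4,7-dimethyl-5-(2,4,6-trimethoxyphenyl)oct-2-en-4-yl]-6-(triethylsilyloxy)nona-2,7-dienoate, via alkyllithium 25 (not isolated), via alkylzinc chloride 26 (not isolated)
Conditions: t-BuLi (2 equiv), Et2O, −78 °C; ZnCl2, THF, −78 °C → rt; 12, PdCl2(dppf) (5 mol %), THF, 50 °C
Reagents that add atoms: none
Why: Lithium–iodine exchange, transmetalation to zinc and Negishi sp3–sp2 cross-coupling form C5–C6; oxidative addition and reductive elimination retain the alkene geometry, so C6 ends cis to the ester, and the chelating ferrocenyl diphosphine suppresses β-hydride elimination.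

Step 17
Reactants: 27 2-(trimethylsilyl)ethyl (2E,5S,6S,7E)-5-[2-(tert-butyldimethylsilyloxy)propan-2-yl]-3-[(2E,4R,5S)-4,7-dimethyl-5-(2,4,6-trimethoxyphenyl)oct-2-en-4-yl]-6-(triethylsilyloxy)nona-2,7-dienoate
Product: 28 (2E,5S,6S,7E)-5-[2-(tert-butyldimethylsilyloxy)propan-2-yl]-3-[(2E,4R,5S)-4,7-dimethyl-5-(2,4,6-trimethoxyphenyl)oct-2-en-4-yl]-6-hydroxynona-2,7-dienoic acid
Conditions: Bu4NF (3 equiv), THF, 0 °C → rt; aq. NH4Cl
Reagents that add atoms: none
Why: Fluoride triggers β-elimination of the 2-(trimethylsilyl)ethyl ester (ethene and a fluorosilane leave) and cleaves the secondary triethylsilyl ether, while the hindered tertiary tert-butyldimethylsilyl ether stays.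

Step 18
Reactants: 28 (2E,5S,6S,7E)-5-[2-(tert-butyldimethylsilyloxy)propan-2-yl]-3-[(2E,4R,5S)-4,7-dimethyl-5-(2,4,6-trimethoxyphenyl)oct-2-en-4-yl]-6-hydroxynona-2,7-dienoic acid
Product: 30 (6S,7S)-6-[2-(tert-butyldimethylsilyloxy)propan-2-yl]-4-[(2E,4R,5S)-4,7-dimethyl-5-(2,4,6-trimethoxyphenyl)oct-2-en-4-yl]-7-[(E)-prop-1-enyl]-6,7-dihydro-5H-oxepin-2-one, via mixed anhydride 29 (not isolated)
Conditions: 2,4,6-Cl3C6H2COCl, Et3N, THF, rt; then DMAP, toluene, 80 °C, high dilution
Reagents that add atoms: none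
Why: Yamaguchi lactonisation; DMAP opens the mixed anhydride and the C8 hydroxyl closes the seven-membered ring, helped by the cis C1=C5 alkene that holds acid and alcohol on the same side.

Step 19
Reactants: 30 (6S,7S)-6-[2-(tert-butyldimethylsilyloxy)propan-2-yl]-4-[(2E,4R,5S)-4,7-dimethyl-5-(2,4,6-trimethoxyphenyl)oct-2-en-4-yl]-7-[(E)-prop-1-enyl]-6,7-dihydro-5H-oxepin-2-one
Product: 32 (6S,7S)-6-[2-(tert-butyldimethylsilyloxy)propan-2-yl]-4-[(2E,4R,5S)-4,7-dimethyl-5-(2,4,6-trimethoxyphenyl)oct-2-en-4-yl]-7-[(E)-prop-1-enyl]-6,7-dihydrooxepin-2(3H)-one, via potassium dienolate 31 (not isolated)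
Conditions: KN(SiMe3)2, THF, −78 °C; AcOH, −78 °C
Reagents that add atoms: none
Why: Deconjugative protonation; the hindered, non-nucleophilic potassium amide removes a γ-proton at C6 (the only enolisable position of the conjugated lactone) to give the ring dienolate, and kinetic protonation at the α-carbon C1 moves the alkene to C5=C6, which the seven-membered ring holds cis.

Step 20
Reactants: 32 (6S,7S)-6-[2-(tert-butyldimethylsilyloxy)propan-2-yl]-4-[(2E,4R,5S)-4,7-dimethyl-5-(2,4,6-trimethoxyphenyl)oct-2-en-4-yl]-7-[(E)-prop-1-enyl]-6,7-dihydrooxepin-2(3H)-one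
Product: 36 (1R,4R,7R)-4-[2-(tert-butyldimethylsilyloxy)propan-2-yl]-2-[(2E,4R,5S)-4,7-dimethyl-5-(2,4,6-trimethoxyphenyl)oct-2-en-4-yl]-7-methylcyclohepta-2,5-diene-1-carboxylic acid, via lithium dienolate 33 (not isolated), via silyl dienol ether 34 (not isolated), via trimethylsilyl ester 35 (not isolated)
Conditions: LiN(iPr)2, THF, −78 °C; Me3SiCl/Et3N, −78 °C → rt; toluene, 100 °C; then dilute aq. HCl, THF
Reagents that add atoms: none
Why: LiN(iPr)2 removes the doubly activated C1 proton to give dienolate 33, O-silylation gives the cyclic silyl dienol ether 34, and on heating its C1=C2–O–C8–C9=C10 array undergoes the [3,3] shift that forms C1–C10 and breaks O–C8, leaving silyl ester 35, which is hydrolysed to acid 36. The closest known reaction type is the Ireland–Claisen (ester-enolate Claisen) rearrangement of alkenyl-substituted lactones to cycloalkenecarboxylic acids. The seven-membered carbocycle (C1, C5–C10) is closed by this suprafacial sigmatropic C–C bond formation; because the C5=C6–C7 chain bridges the two ends of the six-atom array, only a boat transition state is possible and the new ring alkene C8=C9 is necessarily cis. C10 is bonded on the face of the propenyl group from which oxygen leaves C8, so the absolute configuration of C10 and of C1 is dictated by C8, which was set in step 12. The cis relation of H1 and H10 follows from the boat geometry combined with the (E)-propenyl group and the ring-fixed ketene acetal geometry. The step needs enolisation only at C1 and silylation on oxygen: C1 carries the only protons that are both α to the carbonyl and allylic, and Me3SiCl with Et3N silylates lithium ester enolates on oxygen. It also needs the bulky C7 substituent out of the way, and in this syn-aldol-derived lactone it is anti to the C8–O bond and points to the open face of the bicyclic transition state.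

Step 21
Reactants: 36 (1R,4R,7R)-4-[2-(tert-butyldimethylsilyloxy)propan-2-yl]-2-[(2E,4R,5S)-4,7-dimethyl-5-(2,4,6-trimethoxyphenyl)oct-2-en-4-yl]-7-methylcyclohepta-2,5-diene-1-carboxylic acid
Product: 37 [(1R,4R,7R)-4-[2-(tert-butyldimethylsilyloxy)propan-2-yl]-2-[(2E,4R,5S)-4,7-dimethyl-5-(2,4,6-trimethoxyphenyl)oct-2-en-4-yl]-7-methylcyclohepta-2,5-dien-1-yl]methanol
Conditions: LiAlH4, Et2O, 0 °C
Reagents that add atoms: none
Why: Hydride reduction of the acid (as its carboxylate) to the primary alcohol; the carboxylate is not enolised, so C1 keeps its configuration.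

Step 22
Reactants: 37 [(1R,4R,7R)-4-[2-(tert-butyldimethylsilyloxy)propan-2-yl]-2-[(2E,4R,5S)-4,7-dimethyl-5-(2,4,6-trimethoxyphenyl)oct-2-en-4-yl]-7-methylcyclohepta-2,5-dien-1-yl]methanol
Product: 38 (1R,4R,7R)-4-[2-(tert-butyldimethylsilyloxy)propan-2-yl]-2-[(2E,4R,5S)-4,7-dimethyl-5-(2,4,6-trimethoxyphenyl)oct-2-en-4-yl]-7-methylcyclohepta-2,5-diene-1-carbaldehyde
Conditions: Dess–Martin periodinane, NaHCO3, CH2Cl2, 0 °C
Reagents that add atoms: none
Why: Dess–Martin oxidation under buffered, non-basic conditions gives the aldehyde without epimerising C1 or drawing the C5=C6 alkene into conjugation; the aldehyde is used at once.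

Step 23
Reactants: 38 (1R,4R,7R)-4-[2-(tert-butyldimethylsilyloxy)propan-2-yl]-2-[(2E,4R,5S)-4,7-dimethyl-5-(2,4,6-trimethoxyphenyl)oct-2-en-4-yl]-7-methylcyclohepta-2,5-diene-1-carbaldehyde
Product: 39 (1R,4R,7R)-4-[2-(tert-butyldimethylsilyloxy)propan-2-yl]-2-[(2E,4R,5S)-4,7-dimethyl-5-(2,4,6-trimethoxyphenyl)oct-2-en-4-yl]-1-ethenyl-7-methylcyclohepta-2,5-diene (locants as in 36)
Conditions: Cp2TiMe2, toluene, 65 °C, dark
Reagents that add atoms: dimethyltitanocene (Cp2TiMe2), C[Ti](C)(C1C=CC=C1)C2C=CC=C2
Why: Petasis methylenation; the methylidene Cp2Ti=CH2 formed on heating converts the aldehyde into the vinyl group through an oxatitanacyclobutane without any base, so the allylic α-centre C1 is not epimerised.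

Step 24
Reactants: 39 (1R,4R,7R)-4-[2-(tert-butyldimethylsilyloxy)propan-2-yl]-2-[(2E,4R,5S)-4,7-dimethyl-5-(2,4,6-trimethoxyphenyl)oct-2-en-4-yl]-1-ethenyl-7-methylcyclohepta-2,5-diene
Product: 40 tert-butyl({2-[(1R,3aR,4R,7R)-1,4-dimethyl-1-[(1S)-3-methyl-1-(2,4,6-trimethoxyphenyl)butyl]-1,3a,4,7-tetrahydroazulen-7-yl]propan-2-yl}oxy)dimethylsilane
Conditions: second-generation Grubbs catalyst RuCl2(=CHPh)(PCy3)(H2IMes) (5 mol %), CH2Cl2, 40 °C
Reagents that add atoms: none
Why: Ring-closing metathesis between the C1 vinyl and C4 propenyl groups closes the cyclopentene (C2=C3) with loss of propene; the trisubstituted C5=C6 and the unstrained ring alkene C8=C9 are much poorer partners.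

Step 25
Reactants: 40 tert-butyl({2-[(1R,3aR,4R,7R)-1,4-dimethyl-1-[(1S)-3-methyl-1-(2,4,6-trimethoxyphenyl)butyl]-1,3a,4,7-tetrahydroazulen-7-yl]propan-2-yl}oxy)dimethylsilane
Product: 41 tert-butyl({2-[(1R,3aR,4R,7R)-1,4-dimethyl-1-[(1S)-3-methyl-1-(2,4,6-trimethoxyphenyl)butyl]-1,2,3,3a,4,5,6,7-octahydroazulen-7-yl]propan-2-yl}oxy)dimethylsilane
Conditions: H2 (1 atm), RhCl(PPh3)3 (10 mol %), benzene/EtOH, rt
Reagents that add atoms: none
Why: Homogeneous hydrogenation with RhCl(PPh3)3 reduces the two cis-disubstituted ring alkenes (C2=C3, C8=C9) and leaves the hindered trisubstituted C5=C6 alkene; no stereocentre is created.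

Step 26
Reactants: 41 tert-butyl({2-[(1R,3aR,4R,7R)-1,4-dimethyl-1-[(1S)-3-methyl-1-(2,4,6-trimethoxyphenyl)butyl]-1,2,3,3a,4,5,6,7-octahydroazulen-7-yl]propan-2-yl}oxy)dimethylsilane
Product: 44 5-[(1S)-1-[(1R,3aR,4R,7R)-7-[2-(tert-butyldimethylsilyloxy)propan-2-yl]-1,4-dimethyl-1,2,3,3a,4,5,6,7-octahydroazulen-1-yl]-3-methylbutyl]-2,4,6-trimethoxybenzene-1,3-dicarbaldehyde, via mono-adduct 42 (not isolated), via bis-adduct 43 (not isolated)
Conditions: n-BuLi, TMEDA, THF, 0 °C; DMF, −78 → 0 °C; n-BuLi, 0 °C; DMF; aq. HCl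
Reagents that add atoms: N,N-dimethylformamide, CN(C)C=O
Why: Directed ortho-lithiation at an aryl position flanked by two methoxy groups, then formylation with DMF; the lithium hemiaminal 42 masks the first aldehyde in the flask, so the second position can be lithiated and formylated before aqueous acid releases both aldehydes.

Step 27
Reactants: 44 5-[(1S)-1-[(1R,3aR,4R,7R)-7-[2-(tert-butyldimethylsilyloxy)propan-2-yl]-1,4-dimethyl-1,2,3,3a,4,5,6,7-octahydroazulen-1-yl]-3-methylbutyl]-2,4,6-trimethoxybenzene-1,3-dicarbaldehyde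
Product: 45 5-[(1S)-1-[(1R,3aR,4R,7R)-7-[2-(tert-butyldimethylsilyloxy)propan-2-yl]-1,4-dimethyl-1,2,3,3a,4,5,6,7-octahydroazulen-1-yl]-3-methylbutyl]-2,4,6-trihydroxybenzene-1,3-dicarbaldehyde
Conditions: 4-MeC6H4SLi, HMPA/toluene, 110 °C; aq. HCl
Reagents that add atoms: none
Why: SN2 demethylation by the soft arenethiolate; every methoxy group is ortho or para to a formyl group, which makes the phenoxide a good leaving group, and the basic medium spares the silyl ether, the alkene and the benzylic centre.

Step 28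
Reactants: 45 5-[(1S)-1-[(1R,3aR,4R,7R)-7-[2-(tert-butyldimethylsilyloxy)propan-2-yl]-1,4-dimethyl-1,2,3,3a,4,5,6,7-octahydroazulen-1-yl]-3-methylbutyl]-2,4,6-trihydroxybenzene-1,3-dicarbaldehyde
Product: 46 5-[(1S)-1-[(1R,3aR,4R,7R)-7-(2-hydroxypropan-2-yl)-1,4-dimethyl-1,2,3,3a,4,5,6,7-octahydroazulen-1-yl]-3-methylbutyl]-2,4,6-trihydroxybenzene-1,3-dicarbaldehyde (CNP0281883.3)
Conditions: HF·pyridine, pyridine/THF, rt
Reagents that add atoms: none
Why: Fluoride cleavage of the tertiary silyl ether under buffered conditions that avoid ionisation of the tertiary homoallylic alcohol; this mild step is kept for last.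

## Compound list

1 | isovaleraldehyde (3-methylbutanal) | CC(C)CC=O | starting material
2 | (E)-5-methylhex-2-enal | CC(C)C/C=C/C=O | intermediate
3 | 3,5-dimethoxyphenol | COc1cc(O)cc(OC)c1 | starting material
4 | (4S)-5,7-dimethoxy-4-(2-methylpropyl)chroman-2-ol (both C2 epimers) | OC1C[C@H](CC(C)C)c2c(OC)cc(OC)cc2O1 | intermediate
5 | (4S)-5,7-dimethoxy-4-(2-methylpropyl)chroman-2-one | O=C1C[C@H](CC(C)C)c2c(OC)cc(OC)cc2O1 | intermediate
6 | (3S,4S)-3-allyl-5,7-dimethoxy-4-(2-methylpropyl)chroman-2-one (3,4-trans) | O=C1Oc2cc(OC)cc(OC)c2[C@@H](CC(C)C)[C@@H]1CC=C | intermediate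
7 | (3R,4R)-3-allyl-5,7-dimethoxy-3-methyl-4-(2-methylpropyl)chroman-2-one (methyl trans to isobutyl) | O=C1Oc2cc(OC)cc(OC)c2[C@@H](CC(C)C)[C@@]1(C)CC=C | intermediate
8 | (3R,4R)-5,7-dimethoxy-3-methyl-4-(2-methylpropyl)-3-[(E)-prop-1-enyl]chroman-2-one | O=C1Oc2cc(OC)cc(OC)c2[C@@H](CC(C)C)[C@@]1(C)/C=C/C | intermediate
9 | methyl (2R,3R)-3-(2-hydroxy-4,6-dimethoxyphenyl)-2,5-dimethyl-2-[(E)-prop-1-enyl]hexanoate (not isolated) | COC(=O)[C@](C)(/C=C/C)[C@H](CC(C)C)c1c(O)cc(OC)cc1OC | intermediate
10 | methyl (2R,3R)-2,5-dimethyl-2-[(E)-prop-1-enyl]-3-(2,4,6-trimethoxyphenyl)hexanoate | COC(=O)[C@](C)(/C=C/C)[C@H](CC(C)C)c1c(OC)cc(OC)cc1OC | intermediate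
11 | 2-(trimethylsilyl)ethyl (4R,5R)-4,7-dimethyl-3-oxo-4-[(E)-prop-1-enyl]-5-(2,4,6-trimethoxyphenyl)octanoate | C[Si](C)(C)CCOC(=O)CC(=O)[C@](C)(/C=C/C)[C@H](CC(C)C)c1c(OC)cc(OC)cc1OC | intermediate
12 | 2-(trimethylsilyl)ethyl (2Z,4R,5S)-4,7-dimethyl-4-[(E)-prop-1-enyl]-3-(trifluoromethylsulfonyloxy)-5-(2,4,6-trimethoxyphenyl)oct-2-enoate | C[Si](C)(C)CCOC(=O)/C=C(\OS(=O)(=O)C(F)(F)F)[C@](C)(/C=C/C)[C@H](CC(C)C)c1c(OC)cc(OC)cc1OC | intermediate
13 | 3-hydroxy-3-methylbutanoic acid | CC(C)(O)CC(=O)O | starting material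
14 | tert-butyldimethylsilyl 3-(tert-butyldimethylsilyloxy)-3-methylbutanoate (not isolated) | CC(C)(O[Si](C)(C)C(C)(C)C)CC(=O)O[Si](C)(C)C(C)(C)C | intermediate
15 | 3-(tert-butyldimethylsilyloxy)-3-methylbutanoic acid | CC(C)(O[Si](C)(C)C(C)(C)C)CC(=O)O | intermediate
16 | (R)-4-benzyl-1,3-oxazolidin-2-one | O=C1N[C@H](Cc2ccccc2)CO1 | starting material
17 | 3-(tert-butyldimethylsilyloxy)-3-methylbutanoic pivalic anhydride (not isolated) | CC(C)(O[Si](C)(C)C(C)(C)C)CC(=O)OC(=O)C(C)(C)C | intermediate
18 | (R)-4-benzyl-3-[3-(tert-butyldimethylsilyloxy)-3-methylbutanoyl]-1,3-oxazolidin-2-one | CC(C)(O[Si](C)(C)C(C)(C)C)CC(=O)N1[C@H](Cc2ccccc2)COC1=O | intermediate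
19 | (E)-but-2-enal (crotonaldehyde) | C/C=C/C=O | starting material
20 | (Z)-dibutylboron enolate of 18 (not isolated) | CCCCB(CCCC)O/C(=C\C(C)(C)O[Si](C)(C)C(C)(C)C)N1[C@H](Cc2ccccc2)COC1=O | intermediate
21 | (R)-4-benzyl-3-[(2S,3S,4E)-2-[2-(tert-butyldimethylsilyloxy)propan-2-yl]-3-hydroxyhex-4-enoyl]-1,3-oxazolidin-2-one | C/C=C/[C@H](O)[C@@H](C(C)(C)O[Si](C)(C)C(C)(C)C)C(=O)N1[C@H](Cc2ccccc2)COC1=O | intermediate
22 | (R)-4-benzyl-3-[(2S,3S,4E)-2-[2-(tert-butyldimethylsilyloxy)propan-2-yl]-3-(triethylsilyloxy)hex-4-enoyl]-1,3-oxazolidin-2-one | C/C=C/[C@H](O[Si](CC)(CC)CC)[C@@H](C(C)(C)O[Si](C)(C)C(C)(C)C)C(=O)N1[C@H](Cc2ccccc2)COC1=O | intermediate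
23 | (2S,3S,4E)-2-[2-(tert-butyldimethylsilyloxy)propan-2-yl]-3-(triethylsilyloxy)hex-4-en-1-ol | C/C=C/[C@H](O[Si](CC)(CC)CC)[C@@H](C(C)(C)O[Si](C)(C)C(C)(C)C)CO | intermediate
24 | (2S,3S,4E)-2-[2-(tert-butyldimethylsilyloxy)propan-2-yl]-1-iodo-3-(triethylsilyloxy)hex-4-ene | C/C=C/[C@H](O[Si](CC)(CC)CC)[C@@H](C(C)(C)O[Si](C)(C)C(C)(C)C)CI | intermediate
25 | alkyllithium from 24, lithium in place of iodine (not isolated) | C/C=C/[C@H](O[Si](CC)(CC)CC)[C@@H](C(C)(C)O[Si](C)(C)C(C)(C)C)C[Li] | intermediate
26 | alkylzinc chloride from 25, ZnCl in place of lithium (not isolated) | C/C=C/[C@H](O[Si](CC)(CC)CC)[C@@H](C(C)(C)O[Si](C)(C)C(C)(C)C)C[Zn]Cl | intermediate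
27 | 2-(trimethylsilyl)ethyl (2E,5S,6S,7E)-5-[2-(tert-butyldimethylsilyloxy)propan-2-yl]-3-[(2E,4R,5S)-4,7-dimethyl-5-(2,4,6-trimethoxyphenyl)oct-2-en-4-yl]-6-(triethylsilyloxy)nona-2,7-dienoate | C[Si](C)(C)CCOC(=O)/C=C(\C[C@H](C(C)(C)O[Si](C)(C)C(C)(C)C)[C@@H](O[Si](CC)(CC)CC)/C=C/C)[C@](C)(/C=C/C)[C@H](CC(C)C)c1c(OC)cc(OC)cc1OC | intermediate
28 | (2E,5S,6S,7E)-5-[2-(tert-butyldimethylsilyloxy)propan-2-yl]-3-[(2E,4R,5S)-4,7-dimethyl-5-(2,4,6-trimethoxyphenyl)oct-2-en-4-yl]-6-hydroxynona-2,7-dienoic acid | OC(=O)/C=C(\C[C@H](C(C)(C)O[Si](C)(C)C(C)(C)C)[C@@H](O)/C=C/C)[C@](C)(/C=C/C)[C@H](CC(C)C)c1c(OC)cc(OC)cc1OC | intermediate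
29 | mixed 2,4,6-trichlorobenzoic anhydride of 28 (not isolated) | O=C(OC(=O)/C=C(\C[C@H](C(C)(C)O[Si](C)(C)C(C)(C)C)[C@@H](O)/C=C/C)[C@](C)(/C=C/C)[C@H](CC(C)C)c1c(OC)cc(OC)cc1OC)c1c(Cl)cc(Cl)cc1Cl | intermediate
30 | (6S,7S)-6-[2-(tert-butyldimethylsilyloxy)propan-2-yl]-4-[(2E,4R,5S)-4,7-dimethyl-5-(2,4,6-trimethoxyphenyl)oct-2-en-4-yl]-7-[(E)-prop-1-enyl]-6,7-dihydro-5H-oxepin-2-one (conjugated lactone) | O=C1C=C(C[C@H](C(C)(C)O[Si](C)(C)C(C)(C)C)[C@H](/C=C/C)O1)[C@](C)(/C=C/C)[C@H](CC(C)C)c2c(OC)cc(OC)cc2OC | intermediate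
31 | potassium dienolate of lactone 30 (not isolated) | [K]OC1=CC(=C[C@H](C(C)(C)O[Si](C)(C)C(C)(C)C)[C@H](/C=C/C)O1)[C@](C)(/C=C/C)[C@H](CC(C)C)c2c(OC)cc(OC)cc2OC | intermediate
32 | (6S,7S)-6-[2-(tert-butyldimethylsilyloxy)propan-2-yl]-4-[(2E,4R,5S)-4,7-dimethyl-5-(2,4,6-trimethoxyphenyl)oct-2-en-4-yl]-7-[(E)-prop-1-enyl]-6,7-dihydrooxepin-2(3H)-one (ε-lactone with C5=C6) | O=C1CC(=C[C@H](C(C)(C)O[Si](C)(C)C(C)(C)C)[C@H](/C=C/C)O1)[C@](C)(/C=C/C)[C@H](CC(C)C)c2c(OC)cc(OC)cc2OC | intermediate
33 | lithium dienolate of lactone 32 (not isolated) | [Li]OC1=CC(=C[C@H](C(C)(C)O[Si](C)(C)C(C)(C)C)[C@H](/C=C/C)O1)[C@](C)(/C=C/C)[C@H](CC(C)C)c2c(OC)cc(OC)cc2OC | intermediate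
34 | 2-(trimethylsilyloxy)-6,7-dihydrooxepine (silyl dienol ether) of 32 (not isolated) | C[Si](C)(C)OC1=CC(=C[C@H](C(C)(C)O[Si](C)(C)C(C)(C)C)[C@H](/C=C/C)O1)[C@](C)(/C=C/C)[C@H](CC(C)C)c2c(OC)cc(OC)cc2OC | intermediate
35 | trimethylsilyl ester of acid 36 (not isolated) | C[Si](C)(C)OC(=O)[C@H]1C(=C[C@H](C(C)(C)O[Si](C)(C)C(C)(C)C)C=C[C@H]1C)[C@](C)(/C=C/C)[C@H](CC(C)C)c2c(OC)cc(OC)cc2OC | intermediate
36 | (1R,4R,7R)-4-[2-(tert-butyldimethylsilyloxy)propan-2-yl]-2-[(2E,4R,5S)-4,7-dimethyl-5-(2,4,6-trimethoxyphenyl)oct-2-en-4-yl]-7-methylcyclohepta-2,5-diene-1-carboxylic acid | OC(=O)[C@H]1C(=C[C@H](C(C)(C)O[Si](C)(C)C(C)(C)C)C=C[C@H]1C)[C@](C)(/C=C/C)[C@H](CC(C)C)c2c(OC)cc(OC)cc2OC | intermediate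
37 | [(1R,4R,7R)-4-[2-(tert-butyldimethylsilyloxy)propan-2-yl]-2-[(2E,4R,5S)-4,7-dimethyl-5-(2,4,6-trimethoxyphenyl)oct-2-en-4-yl]-7-methylcyclohepta-2,5-dien-1-yl]methanol | OC[C@H]1C(=C[C@H](C(C)(C)O[Si](C)(C)C(C)(C)C)C=C[C@H]1C)[C@](C)(/C=C/C)[C@H](CC(C)C)c2c(OC)cc(OC)cc2OC | intermediate
38 | (1R,4R,7R)-4-[2-(tert-butyldimethylsilyloxy)propan-2-yl]-2-[(2E,4R,5S)-4,7-dimethyl-5-(2,4,6-trimethoxyphenyl)oct-2-en-4-yl]-7-methylcyclohepta-2,5-diene-1-carbaldehyde | O=C[C@H]1C(=C[C@H](C(C)(C)O[Si](C)(C)C(C)(C)C)C=C[C@H]1C)[C@](C)(/C=C/C)[C@H](CC(C)C)c2c(OC)cc(OC)cc2OC | intermediate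
39 | (1R,4R,7R)-4-[2-(tert-butyldimethylsilyloxy)propan-2-yl]-2-[(2E,4R,5S)-4,7-dimethyl-5-(2,4,6-trimethoxyphenyl)oct-2-en-4-yl]-1-ethenyl-7-methylcyclohepta-2,5-diene (locants as in 36) | C=C[C@H]1C(=C[C@H](C(C)(C)O[Si](C)(C)C(C)(C)C)C=C[C@H]1C)[C@](C)(/C=C/C)[C@H](CC(C)C)c2c(OC)cc(OC)cc2OC | intermediate
40 | tert-butyl({2-[(1R,3aR,4R,7R)-1,4-dimethyl-1-[(1S)-3-methyl-1-(2,4,6-trimethoxyphenyl)butyl]-1,3a,4,7-tetrahydroazulen-7-yl]propan-2-yl}oxy)dimethylsilane | CC(C)C[C@H](c1c(OC)cc(OC)cc1OC)[C@@]2(C)C=C[C@H]3C2=C[C@H](C(C)(C)O[Si](C)(C)C(C)(C)C)C=C[C@H]3C | intermediate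
41 | tert-butyl({2-[(1R,3aR,4R,7R)-1,4-dimethyl-1-[(1S)-3-methyl-1-(2,4,6-trimethoxyphenyl)butyl]-1,2,3,3a,4,5,6,7-octahydroazulen-7-yl]propan-2-yl}oxy)dimethylsilane | CC(C)C[C@H](c1c(OC)cc(OC)cc1OC)[C@@]2(C)CC[C@H]3C2=C[C@H](C(C)(C)O[Si](C)(C)C(C)(C)C)CC[C@H]3C | intermediate
42 | lithium α-(dimethylamino)alkoxide from 41, one aryl position formylated and masked (not isolated) | CC(C)C[C@H](c1c(OC)c(C(O[Li])N(C)C)c(OC)cc1OC)[C@@]2(C)CC[C@H]3C2=C[C@H](C(C)(C)O[Si](C)(C)C(C)(C)C)CC[C@H]3C | intermediate
43 | bis[lithium α-(dimethylamino)alkoxide] from 41, both aryl positions (not isolated) | CC(C)C[C@H](c1c(OC)c(C(O[Li])N(C)C)c(OC)c(C(O[Li])N(C)C)c1OC)[C@@]2(C)CC[C@H]3C2=C[C@H](C(C)(C)O[Si](C)(C)C(C)(C)C)CC[C@H]3C | intermediate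
44 | 5-[(1S)-1-[(1R,3aR,4R,7R)-7-[2-(tert-butyldimethylsilyloxy)propan-2-yl]-1,4-dimethyl-1,2,3,3a,4,5,6,7-octahydroazulen-1-yl]-3-methylbutyl]-2,4,6-trimethoxybenzene-1,3-dicarbaldehyde | CC(C)C[C@H](c1c(OC)c(C=O)c(OC)c(C=O)c1OC)[C@@]2(C)CC[C@H]3C2=C[C@H](C(C)(C)O[Si](C)(C)C(C)(C)C)CC[C@H]3C | intermediate
45 | 5-[(1S)-1-[(1R,3aR,4R,7R)-7-[2-(tert-butyldimethylsilyloxy)propan-2-yl]-1,4-dimethyl-1,2,3,3a,4,5,6,7-octahydroazulen-1-yl]-3-methylbutyl]-2,4,6-trihydroxybenzene-1,3-dicarbaldehyde | CC(C)C[C@H](c1c(O)c(C=O)c(O)c(C=O)c1O)[C@@]2(C)CC[C@H]3C2=C[C@H](C(C)(C)O[Si](C)(C)C(C)(C)C)CC[C@H]3C | intermediate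
46 | 5-[(1S)-1-[(1R,3aR,4R,7R)-7-(2-hydroxypropan-2-yl)-1,4-dimethyl-1,2,3,3a,4,5,6,7-octahydroazulen-1-yl]-3-methylbutyl]-2,4,6-trihydroxybenzene-1,3-dicarbaldehyde (CNP0281883.3) | CC(C)C[C@H](c1c(O)c(C=O)c(O)c(C=O)c1O)[C@@]1(C)CC[C@H]2C1=C[C@H](C(C)(C)O)CC[C@H]2C | target

## Step count and least certain steps

Total: 28 steps. Longest linear sequence: 22 steps (steps 1–9, then 16–28). The aldol half takes 6 steps (10–15) and joins at step 16.

**Step 20 (key step).** The conjugated silyl dienol ether may decompose thermally or hydrolyse before it rearranges, because the boat transition state must twist the dienol ether out of planarity and pyramidalise C1 next to the bulky C5 substituent. Ionisation of the allylic C8–O bond at 100 °C could compete. Fallback, from 32 back to 36: soft enolisation of 32 with dicyclohexylboron triflate and Et3N at −78 °C gives the dicyclohexylboron dienol ether of lactone 32, F1, without a lithium dienolate. Boron ketene acetals of allylic esters undergo the same [3,3] shift at or below room temperature, and mild aqueous work-up releases acid 36.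

**Step 2.** C-alkylation para to the hydroxyl (between the methoxy groups, where no hemiacetal can close) may compete, and the β-branched enal may give poor face discrimination. Fallback, from 3 back to 5: Pechmann condensation of 3 with commercial ethyl 5-methyl-3-oxohexanoate (acid catalysis) gives 5,7-dimethoxy-4-(2-methylpropyl)coumarin F2. Enantioselective conjugate reduction of F2 with a chiral bisphosphine CuH catalyst, generated from Cu(OAc)2, a SEGPHOS-type ligand and a silane, then gives lactone 5.

**Step 16.** Transmetalation and reductive elimination at the vinyl triflate, which carries the quaternary carbon, may be slow; the alkylzinc reagent would then be lost to protonation or β-hydride elimination and the triflate to hydrolysis. Fallback, from 10 and 25 back to 27, using carbonyl addition in place of cross-coupling: ester 10 is reduced with iBu2AlH to (2R,3R)-2,5-dimethyl-2-[(E)-prop-1-enyl]-3-(2,4,6-trimethoxyphenyl)hexanal F3. Alkyllithium 25 adds to it to give the secondary alcohol F4, and Dess–Martin oxidation gives the C5 ketone F5. Peterson olefination of F5 with lithiated 2-(trimethylsilyl)ethyl (trimethylsilyl)acetate gives ester 27, the ester group settling away from the quaternary carbon.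

**Step 26.** The second lithiation may stop short, because the mono-adduct is a poorer substrate and consumes base by aggregation; butyl addition to aldehyde released too early is a second loss. Fallback, from 41 back to 44: N-bromosuccinimide in MeCN at −20 °C brominates both free aryl positions to give the 3,5-dibromo-2,4,6-trimethoxyphenyl analogue of 41, F6. Double bromine–lithium exchange with t-BuLi at −78 °C and a DMF quench then give dialdehyde 44.

## Further compounds

F1 | step 20 | dicyclohexylboron dienol ether of lactone 32 | C1CCCCC1B(C3CCCCC3)OC4=CC(=C[C@H](C(C)(C)O[Si](C)(C)C(C)(C)C)[C@H](/C=C/C)O4)[C@](C)(/C=C/C)[C@H](CC(C)C)c2c(OC)cc(OC)cc2OC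
F2 | step 2 | 5,7-dimethoxy-4-(2-methylpropyl)coumarin | CC(C)CC1=CC(=O)Oc2cc(OC)cc(OC)c12
F3 | step 16 | (2R,3R)-2,5-dimethyl-2-[(E)-prop-1-enyl]-3-(2,4,6-trimethoxyphenyl)hexanal | O=C[C@](C)(/C=C/C)[C@H](CC(C)C)c1c(OC)cc(OC)cc1OC
F4 | step 16 | secondary alcohol from addition of 25 to F3 (both C5 epimers) | C/C=C/[C@H](O[Si](CC)(CC)CC)[C@@H](C(C)(C)O[Si](C)(C)C(C)(C)C)CC(O)[C@](C)(/C=C/C)[C@H](CC(C)C)c1c(OC)cc(OC)cc1OC
F5 | step 16 | C5 ketone from oxidation of F4 | C/C=C/[C@H](O[Si](CC)(CC)CC)[C@@H](C(C)(C)O[Si](C)(C)C(C)(C)C)CC(=O)[C@](C)(/C=C/C)[C@H](CC(C)C)c1c(OC)cc(OC)cc1OC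
F6 | step 26 | 3,5-dibromo-2,4,6-trimethoxyphenyl analogue of 41 | CC(C)C[C@H](c1c(OC)c(Br)c(OC)c(Br)c1OC)[C@@]2(C)CC[C@H]3C2=C[C@H](C(C)(C)O[Si](C)(C)C(C)(C)C)CC[C@H]3C
A1 | alternative 1 | 2-substituted malonyl dichloride carrying C1′ and the silyl-protected hydroazulene | CC(C)C[C@H](C(C(=O)Cl)C(=O)Cl)[C@@]1(C)CC[C@H]2C1=C[C@H](C(C)(C)O[Si](CC)(CC)CC)CC[C@H]2C
A2 | alternative 1 | dimethyl 3-oxoglutarate | COC(=O)CC(=O)CC(=O)OC
A3 | alternative 1 | dimethyl 2,4,6-trihydroxy-5-alkylisophthalate with the full skeleton | CC(C)C[C@H](c1c(O)c(C(=O)OC)c(O)c(C(=O)OC)c1O)[C@@]1(C)CC[C@H]2C1=C[C@H](C(C)(C)O[Si](CC)(CC)CC)CC[C@H]2C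
A4 | alternative 2 | trans-decalin C6-ol C5-mesylate (equatorial sulfonate) | CC(C)C[C@H](c1c(OC)cc(OC)cc1OC)[C@@]1(C)CC[C@H]2[C@](O)([C@@H]1OS(C)(=O)=O)[C@H](C(C)(C)O[Si](CC)(CC)CC)CC[C@H]2C
A5 | alternative 2 | cis-fused hydroazulen-6-one | CC(C)C[C@H](c1c(OC)cc(OC)cc1OC)[C@@]1(C)CC[C@H]2[C@@H]1C(=O)[C@H](C(C)(C)O[Si](CC)(CC)CC)CC[C@H]2C
A6 | alternative 3 | hydroazulene C4 carbaldehyde | O=C[C@@]1(C)CC[C@H]2C1=C[C@H](C(C)(C)O)CC[C@H]2C
A7 | alternative 3 | 2,4-diformylphloroglucinol | O=Cc1c(O)cc(O)c(C=O)c1O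
A8 | alternative 3 | ortho-quinone methide from A6 and A7 | O=C1C(C=O)=C(O)C(C=O)=C(O)C1=C[C@@]1(C)CC[C@H]2C1=C[C@H](C(C)(C)O)CC[C@H]2C
A9 | alternative 3 | methallyltrimethylsilane | CC(=C)C[Si](C)(C)C
A10 | alternative 3 | methallyl analogue of the target | CC(=C)C[C@H](c1c(O)c(C=O)c(O)c(C=O)c1O)[C@@]1(C)CC[C@H]2C1=C[C@H](C(C)(C)O)CC[C@H]2C
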